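**Retrosynthetic overview**
1. Target ⇒ acetylation of C9–OH, preceded by Yamaguchi esterification of C8–OH with (2S,3S)-2,3-dimethyloxirane-2-carboxylic acid (from catalytic Sharpless epoxidation of angelyl alcohol), on a germacranolide whose 8,9-diol is differentiated as PMB/TBS ethers.
2. Germacranolide ⇒ open-chain C6 enal / (Z)-2-(bromomethyl)acrylate: CrCl2 allylation closes the ten-membered carbocycle first (C6–C7), the α-methylene-γ-lactone second, in the same flask.
3. Open-chain precursor ⇒ C7 aldehyde + methyl propiolate (vinylalumination, then SN2′ bromide); C9–C10 by chelation-controlled addition of a (Z)-alkenylmagnesium (geraniol, Stork–Zhao iodide) to a C7–C9 α-alkoxy aldehyde.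
4. C7–C9 aldehyde ⇒ lipase desymmetrisation of prochiral 2-O-PMB-glycerol diacetate, which sets the first stereocentre (C8).

Abbreviations: PMB = 4-methoxybenzyl, TBS = tert-butyldimethylsilyl, TES = triethylsilyl. Locants C1–C15 are germacrane numbering; α/β are as in the usual germacranolide drawing.

Assumption: the lipase of step 4 hydrolyses the pro-S acetate of 4, as it does with the 2-O-benzyl analogue; acylation of diol 3 with vinyl acetate by a lipase picked for that purpose from a commercial panel would give the complementary arm selectivity.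

**Route**

Step 1
Reactants: 1 2,2-dimethyl-1,3-dioxan-5-ol
Product: 2 5-(PMB-oxy)-2,2-dimethyl-1,3-dioxane
Conditions: NaH, PMBCl, Bu4NI (cat.), THF/DMF, 0 °C → rt
Reagents that add atoms: 4-methoxybenzyl chloride, COc1ccc(CCl)cc1
Why: Williamson etherification of the only free hydroxyl puts the chelating, DDQ-cleavable PMB group on the future O8; no stereocentre.

Step 2
Reactants: 2 5-(PMB-oxy)-2,2-dimethyl-1,3-dioxane
Product: 3 2-(PMB-oxy)propane-1,3-diol
Conditions: AcOH/H2O (4:1), rt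
Reagents that add atoms: none
Why: Acid-catalysed acetal hydrolysis frees the prochiral 1,3-diol; the PMB ether is stable to dilute acetic acid.

Step 3
Reactants: 3 2-(PMB-oxy)propane-1,3-diol
Product: 4 2-(PMB-oxy)propane-1,3-diyl diacetate
Conditions: Ac2O, pyridine, DMAP (cat.), CH2Cl2, rt
Reagents that add atoms: acetic anhydride, CC(=O)OC(C)=O
Why: DMAP-catalysed acetylation of both primary alcohols gives the prochiral diester substrate for the enzyme.

Step 4
Reactants: 4 2-(PMB-oxy)propane-1,3-diyl diacetate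
Product: 5 (2R)-3-hydroxy-2-(PMB-oxy)propyl acetate
Conditions: lipase (Burkholderia cepacia lipase, Amano PS), KH2PO4/K2HPO4 buffer (100 mM, pH 7.0), i-Pr2O (10% v/v), 25 °C, stopped at one equivalent of hydrolysis
Reagents that add atoms: none
Why: Enzymatic desymmetrisation: the lipase hydrolyses only one of the two enantiotopic acetates of the prochiral diester, which sets the first stereocentre of the route (future C8, 2R) by asymmetric catalysis.

Step 5
Reactants: 5 (2R)-3-hydroxy-2-(PMB-oxy)propyl acetate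
Product: 6 (2S)-2-(PMB-oxy)-3-(TES-oxy)propyl acetate
Conditions: TESCl, imidazole, CH2Cl2, 0 °C (5 used at once)
Reagents that add atoms: chlorotriethylsilane, CC[Si](Cl)(CC)CC
Why: Fast silylation of the free arm under cold, near-neutral conditions fixes the two arms as different groups before acyl migration can erode the ee; the descriptor changes by CIP priority only.

Step 6
Reactants: 6 (2S)-2-(PMB-oxy)-3-(TES-oxy)propyl acetate
Product: 7 (2S)-2-(PMB-oxy)-3-(TES-oxy)propan-1-ol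
Conditions: i-Bu2AlH (2.5 equiv), CH2Cl2, −78 °C; aq. KNaC4H4O6
Reagents that add atoms: none
Why: Reductive ester cleavage by hydride at −78 °C removes the acetate without base, so neither silyl nor acyl migration between the arms can racemise C8.

Step 7
Reactants: 7 (2S)-2-(PMB-oxy)-3-(TES-oxy)propan-1-ol
Product: 8 (2R)-2-(PMB-oxy)-3-(TES-oxy)propanal
Conditions: Dess–Martin periodinane, pyridine, CH2Cl2, 0 °C → rt (used crude)
Reagents that add atoms: none
Why: Buffered Dess–Martin oxidation gives the α-alkoxy aldehyde (C9) without epimerising C8.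

Step 8
Reactants: 9 geraniol
Product: 10 geranyl TBS ether
Conditions: TBSCl, imidazole, CH2Cl2, rt
Reagents that add atoms: tert-butyldimethylsilyl chloride, CC(C)(C)[Si](C)(C)Cl
Why: Standard silyl ether formation protects the future C6 oxygen against the organometallic steps.

Step 9
Reactants: 10 geranyl TBS ether
Product: 11 6,7-epoxygeranyl TBS ether (racemic)
Conditions: mCPBA (1.0 equiv), CH2Cl2, −20 → 0 °C
Reagents that add atoms: 3-chloroperoxybenzoic acid, OOC(=O)c1cccc(Cl)c1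
Why: Prilezhaev epoxidation takes the more electron-rich distal alkene (the 2,3-alkene is deactivated by the allylic oxygen); the racemic epoxide stereocentre is erased in step 10.

Step 10
Reactants: 11 6,7-epoxygeranyl TBS ether (racemic)
Product: 12 (4E)-6-(TBS-oxy)-4-methylhex-4-enal
Conditions: H5IO6 (1.2 equiv), THF/Et2O, 0 °C, 30 min
Reagents that add atoms: none
Why: Periodic acid opens the epoxide and cleaves the resulting glycol (Malaprade-type cleavage) to the C1 aldehyde and acetone, leaving the E-alkene (C4=C5) untouched.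

Step 11
Reactants: 12 (4E)-6-(TBS-oxy)-4-methylhex-4-enal
Product: 13 tert-butyl{[(2E,6Z)-7-iodo-3-methylocta-2,6-dien-1-yl]oxy}dimethylsilane
Conditions: EtPPh3I, n-BuLi, THF, 0 °C → rt; iodine, −78 °C; NaN(SiMe3)2, −20 °C; then 12, −78 °C → rt
Reagents that add atoms: ethyltriphenylphosphonium iodide, CC[P+](c1ccccc1)(c1ccccc1)c1ccccc1.[I-]; iodine, [I][I]
Why: Stork–Zhao–Wittig olefination: the α-iodo ylide reacts under kinetic control to give the (Z)-2-iodoalkene, with iodine cis to the chain, which fixes the 1(10)Z geometry.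

Step 12
Reactants: 13 tert-butyl{[(2E,6Z)-7-iodo-3-methylocta-2,6-dien-1-yl]oxy}dimethylsilane, 8 (2R)-2-(PMB-oxy)-3-(TES-oxy)propanal
Product: 16 (2R,3R,4Z,8E)-10-(TBS-oxy)-2-(PMB-oxy)-4,8-dimethyl-1-(TES-oxy)deca-4,8-dien-3-ol, via alkenyllithium 14 (not isolated), via alkenylmagnesium bromide 15 (not isolated)
Conditions: 13, t-BuLi (2.1 equiv), Et2O, −78 °C; MgBr2·OEt2, −78 → −40 °C; then 8 (premixed with MgBr2·OEt2), CH2Cl2, −78 °C
Reagents that add atoms: none
Why: Lithium–iodine exchange and transmetalation keep the alkene geometry, and Cram-chelate-controlled addition (five-membered magnesium chelate of C=O and the PMB ether, attack from the face opposite C7) sets C9 as R, syn to O8.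

Step 13
Reactants: 16 (2R,3R,4Z,8E)-10-(TBS-oxy)-2-(PMB-oxy)-4,8-dimethyl-1-(TES-oxy)deca-4,8-dien-3-ol
Product: 17 (2R,3R,4Z,8E)-3,10-bis(TBS-oxy)-2-(PMB-oxy)-4,8-dimethyl-1-(TES-oxy)deca-4,8-diene
Conditions: TBSOTf, 2,6-lutidine, CH2Cl2, −78 → 0 °C
Reagents that add atoms: tert-butyldimethylsilyl triflate, CC(C)(C)[Si](C)(C)OS(=O)(=O)C(F)(F)F
Why: Silyl triflate silylation of the hindered allylic C9 alcohol keeps O9 distinct from O8 (PMB) to the end and blocks β-elimination at the later C7 aldehyde stage.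

Step 14
Reactants: 17 (2R,3R,4Z,8E)-3,10-bis(TBS-oxy)-2-(PMB-oxy)-4,8-dimethyl-1-(TES-oxy)deca-4,8-diene
Product: 18 (2R,3R,4Z,8E)-3,10-bis(TBS-oxy)-2-(PMB-oxy)-4,8-dimethyldeca-4,8-dien-1-ol
Conditions: PPTS (0.1 equiv), MeOH/CH2Cl2 (1:1), 0 °C
Reagents that add atoms: none
Why: Acid-catalysed methanolysis cleaves the primary TES ether far faster than the primary or secondary TBS ethers, which frees only C7–OH.

Step 15
Reactants: 18 (2R,3R,4Z,8E)-3,10-bis(TBS-oxy)-2-(PMB-oxy)-4,8-dimethyldeca-4,8-dien-1-ol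
Product: 19 (2S,3R,4Z,8E)-3,10-bis(TBS-oxy)-2-(PMB-oxy)-4,8-dimethyldeca-4,8-dienal
Conditions: Dess–Martin periodinane, pyridine, CH2Cl2, 0 °C → rt (used crude)
Reagents that add atoms: none
Why: Buffered Dess–Martin oxidation gives the C7 aldehyde without epimerising C8 (descriptor change by CIP only).

Step 16
Reactants: 19 (2S,3R,4Z,8E)-3,10-bis(TBS-oxy)-2-(PMB-oxy)-4,8-dimethyldeca-4,8-dienal
Product: 20 methyl (4R,5R,6Z,10E)-5,12-bis(TBS-oxy)-3-hydroxy-4-(PMB-oxy)-6,10-dimethyl-2-methylidenedodeca-6,10-dienoate (both C3 epimers)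
Conditions: methyl propiolate, i-Bu2AlH, NMO, THF, 0 °C; then 19, 0 °C → rt
Reagents that add atoms: methyl propiolate, C#CC(=O)OC
Why: Vinylalumination (an aluminium-mediated Morita–Baylis–Hillman-type addition) installs C11–C13 quickly under non-basic conditions so C8 is not epimerised; the new carbinol (C7) is a mixture that is erased in step 19.

Step 17
Reactants: 20 methyl (4R,5R,6Z,10E)-5,12-bis(TBS-oxy)-3-hydroxy-4-(PMB-oxy)-6,10-dimethyl-2-methylidenedodeca-6,10-dienoate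
Product: 21 methyl (4R,5R,6Z,10E)-5-(TBS-oxy)-3,12-dihydroxy-4-(PMB-oxy)-6,10-dimethyl-2-methylidenedodeca-6,10-dienoate
Conditions: HF·pyridine, pyridine, THF, 0 °C → rt
Reagents that add atoms: none
Why: Buffered fluoride desilylation removes the unhindered primary allylic TBS ether (C6) much faster than the hindered secondary one at C9.

Step 18
Reactants: 21 methyl (4R,5R,6Z,10E)-5-(TBS-oxy)-3,12-dihydroxy-4-(PMB-oxy)-6,10-dimethyl-2-methylidenedodeca-6,10-dienoate
Product: 22 methyl (4R,5R,6Z,10E)-5-(TBS-oxy)-3-hydroxy-4-(PMB-oxy)-6,10-dimethyl-2-methylidene-12-oxododeca-6,10-dienoate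
Conditions: TEMPO (0.1 equiv), PhI(OAc)2 (1.1 equiv), CH2Cl2, rt
Reagents that add atoms: none
Why: Oxoammonium (TEMPO) oxidation is selective for the primary allylic alcohol over the secondary Baylis–Hillman alcohol and gives the C6 enal without E/Z isomerisation.

Step 19
Reactants: 22 methyl (4R,5R,6Z,10E)-5-(TBS-oxy)-3-hydroxy-4-(PMB-oxy)-6,10-dimethyl-2-methylidene-12-oxododeca-6,10-dienoate
Product: 23 methyl (2Z,4R,5R,6Z,10E)-2-(bromomethyl)-5-(TBS-oxy)-4-(PMB-oxy)-6,10-dimethyl-12-oxododeca-2,6,10-trienoate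
Conditions: NBS, Me2S, CH2Cl2, −20 → 0 °C
Reagents that add atoms: N-bromosuccinimide, O=C1CCC(=O)N1Br
Why: Corey–Kim-type activation of the allylic alcohol followed by SN2′ attack of bromide gives the thermodynamically favoured (Z)-2-(bromomethyl)enoate and removes the C7 carbinol stereocentre.

Step 20
Reactants: 23 methyl (2Z,4R,5R,6Z,10E)-2-(bromomethyl)-5-(TBS-oxy)-4-(PMB-oxy)-6,10-dimethyl-12-oxododeca-2,6,10-trienoate
Product: 26 8α-(PMB-oxy)-9β-(TBS-oxy)-germacra-1(10)Z,4E,11(13)-trien-12,6α-olide (6R,7S,8R,9R), via allylchromium dichloride 24 (not isolated), via hydroxy ester 25 (not isolated)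
Conditions: CrCl2 (divalent chromium, 10 equiv), DMF, rt, syringe pump (final 2 mM); then 40 °C, 2 h
Reagents that add atoms: none
Why: Intramolecular Nozaki–Hiyama (Barbier-type) allylation forms C6–C7 and the ten-membered ring through a cyclic transition state, then the chromium alkoxide lactonises. The ring is expected to enforce the anti (trans-lactone) C6/C7 relationship, and the aldehyde should reach the alkene face on the side of the C9 tether (H8 in the alkene plane to avoid A(1,3) strain, PMB ether outside the ring), giving 6R,7S; this facial selectivity is a prediction, not a certainty.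

Step 21
Reactants: 26 8α-(PMB-oxy)-9β-(TBS-oxy)-germacra-1(10)Z,4E,11(13)-trien-12,6α-olide
Product: 27 8α-hydroxy-9β-(TBS-oxy)-germacra-1(10)Z,4E,11(13)-trien-12,6α-olide
Conditions: DDQ (1.5 equiv), CH2Cl2/KH2PO4–K2HPO4 buffer pH 7 (10:1), 0 °C
Reagents that add atoms: none
Why: Oxidative PMB ether cleavage by DDQ under neutral conditions frees only C8–OH and avoids acid (transannular cyclisation of the 1,5-diene) and base (translactonisation to O8).

Step 22
Reactants: 28 methyl angelate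
Product: 29 (2Z)-2-methylbut-2-en-1-ol
Conditions: i-Bu2AlH (2.2 equiv), Et2O, −78 → 0 °C; aq. KNaC4H4O6
Reagents that add atoms: none
Why: Hydride reduction of the ester gives the Z-allylic alcohol without Z/E isomerisation.

Step 23
Reactants: 29 (2Z)-2-methylbut-2-en-1-ol
Product: 30 [(2R,3S)-2,3-dimethyloxiran-2-yl]methanol
Conditions: Ti(OiPr)4 (10 mol%), (S,S)-(−)-diethyl tartrate (12 mol%), t-BuOOH, 4 Å molecular sieves, CH2Cl2, −20 °C
Reagents that add atoms: tert-butyl hydroperoxide, CC(C)(C)OO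
Why: Catalytic Sharpless asymmetric epoxidation: the titanium tartrate complex delivers oxygen to one face of the allylic alcohol, and the (S,S)-tartrate gives the 2R,3S cis-epoxide.

Step 24
Reactants: 30 [(2R,3S)-2,3-dimethyloxiran-2-yl]methanol
Product: 31 (2S,3S)-2,3-dimethyloxirane-2-carboxylic acid
Conditions: RuCl3·3H2O (2 mol%), NaIO4 (3 equiv), CCl4/MeCN/H2O, rt
Reagents that add atoms: water, O
Why: Catalytic RuO4 oxidation takes the primary alcohol to the acid through the aldehyde hydrate without opening the epoxide; C2 becomes S by CIP priority only.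

Step 25
Reactants: 31 (2S,3S)-2,3-dimethyloxirane-2-carboxylic acid, 27 8α-hydroxy-9β-(TBS-oxy)-germacra-1(10)Z,4E,11(13)-trien-12,6α-olide
Product: 33 8α-[(2S,3S)-2,3-dimethyloxirane-2-carbonyloxy]-9β-(TBS-oxy)-germacra-1(10)Z,4E,11(13)-trien-12,6α-olide, via mixed anhydride 32 (not isolated)
Conditions: 31 (3 equiv), 2,4,6-trichlorobenzoyl chloride, Et3N, toluene, rt; then 27, DMAP, toluene, rt
Reagents that add atoms: none
Why: Yamaguchi esterification (DMAP-catalysed acyl transfer from the mixed anhydride) acylates the hindered C8–OH with retention at C8 and leaves the acid's stereocentres untouched; the neighbouring TBS ether rules out acyl migration.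

Step 26
Reactants: 33 8α-[(2S,3S)-2,3-dimethyloxirane-2-carbonyloxy]-9β-(TBS-oxy)-germacra-1(10)Z,4E,11(13)-trien-12,6α-olide
Product: 34 8α-[(2S,3S)-2,3-dimethyloxirane-2-carbonyloxy]-9β-hydroxy-germacra-1(10)Z,4E,11(13)-trien-12,6α-olide
Conditions: HF·pyridine, pyridine, THF, 0 °C → rt
Reagents that add atoms: none
Why: Buffered fluoride desilylation frees C9–OH under weakly acidic conditions, where the hindered epoxy ester does not migrate to O9 and the electron-poor epoxide is slow to open.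

Step 27
Reactants: 34 8α-[(2S,3S)-2,3-dimethyloxirane-2-carbonyloxy]-9β-hydroxy-germacra-1(10)Z,4E,11(13)-trien-12,6α-olide
Product: 35 CNP0304643.2
Conditions: Ac2O, pyridine, DMAP (cat.), CH2Cl2, 0 °C
Reagents that add atoms: acetic anhydride, CC(=O)OC(C)=O
Why: DMAP-catalysed acetylation of the remaining allylic C9–OH completes the target with no stereocentre touched.

**Compound list**
1 | 2,2-dimethyl-1,3-dioxan-5-ol | CC1(C)OCC(O)CO1 | starting material
2 | 5-(PMB-oxy)-2,2-dimethyl-1,3-dioxane | COc1ccc(COC2COC(C)(C)OC2)cc1 | intermediate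
3 | 2-(PMB-oxy)propane-1,3-diol | COc1ccc(COC(CO)CO)cc1 | intermediate
4 | 2-(PMB-oxy)propane-1,3-diyl diacetate | COc1ccc(COC(COC(C)=O)COC(C)=O)cc1 | intermediate
5 | (2R)-3-hydroxy-2-(PMB-oxy)propyl acetate | CC(=O)OC[C@H](OCc1ccc(OC)cc1)CO | intermediate
6 | (2S)-2-(PMB-oxy)-3-(TES-oxy)propyl acetate | CC(=O)OC[C@H](OCc1ccc(OC)cc1)CO[Si](CC)(CC)CC | intermediate
7 | (2S)-2-(PMB-oxy)-3-(TES-oxy)propan-1-ol | OC[C@H](OCc1ccc(OC)cc1)CO[Si](CC)(CC)CC | intermediate
8 | (2R)-2-(PMB-oxy)-3-(TES-oxy)propanal | O=C[C@H](OCc1ccc(OC)cc1)CO[Si](CC)(CC)CC | intermediate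
9 | geraniol, (2E)-3,7-dimethylocta-2,6-dien-1-ol | CC(C)=CCC/C(C)=C/CO | starting material
10 | geranyl TBS ether | CC(C)=CCC/C(C)=C/CO[Si](C)(C)C(C)(C)C | intermediate
11 | tert-butyl{[(2E)-5-(3,3-dimethyloxiran-2-yl)-3-methylpent-2-en-1-yl]oxy}dimethylsilane (racemic) | CC1(C)OC1CC/C(C)=C/CO[Si](C)(C)C(C)(C)C | intermediate
12 | (4E)-6-(TBS-oxy)-4-methylhex-4-enal | O=CCC/C(C)=C/CO[Si](C)(C)C(C)(C)C | intermediate
13 | tert-butyl{[(2E,6Z)-7-iodo-3-methylocta-2,6-dien-1-yl]oxy}dimethylsilane | C/C(I)=C/CC/C(C)=C/CO[Si](C)(C)C(C)(C)C | intermediate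
14 | alkenyllithium from 13 (lithium in place of iodine, geometry retained) | C/C([Li])=C/CC/C(C)=C/CO[Si](C)(C)C(C)(C)C | intermediate
15 | alkenylmagnesium bromide from 14 (MgBr in place of lithium, geometry retained) | C/C([Mg]Br)=C/CC/C(C)=C/CO[Si](C)(C)C(C)(C)C | intermediate
16 | (2R,3R,4Z,8E)-10-(TBS-oxy)-2-(PMB-oxy)-4,8-dimethyl-1-(TES-oxy)deca-4,8-dien-3-ol | C/C(=C/CC/C(C)=C/CO[Si](C)(C)C(C)(C)C)[C@@H](O)[C@H](OCc1ccc(OC)cc1)CO[Si](CC)(CC)CC | intermediate
17 | (2R,3R,4Z,8E)-3,10-bis(TBS-oxy)-2-(PMB-oxy)-4,8-dimethyl-1-(TES-oxy)deca-4,8-diene | C/C(=C/CC/C(C)=C/CO[Si](C)(C)C(C)(C)C)[C@@H](O[Si](C)(C)C(C)(C)C)[C@H](OCc1ccc(OC)cc1)CO[Si](CC)(CC)CC | intermediate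
18 | (2R,3R,4Z,8E)-3,10-bis(TBS-oxy)-2-(PMB-oxy)-4,8-dimethyldeca-4,8-dien-1-ol | C/C(=C/CC/C(C)=C/CO[Si](C)(C)C(C)(C)C)[C@@H](O[Si](C)(C)C(C)(C)C)[C@H](OCc1ccc(OC)cc1)CO | intermediate
19 | (2S,3R,4Z,8E)-3,10-bis(TBS-oxy)-2-(PMB-oxy)-4,8-dimethyldeca-4,8-dienal | C/C(=C/CC/C(C)=C/CO[Si](C)(C)C(C)(C)C)[C@@H](O[Si](C)(C)C(C)(C)C)[C@H](OCc1ccc(OC)cc1)C=O | intermediate
20 | methyl (4R,5R,6Z,10E)-5,12-bis(TBS-oxy)-3-hydroxy-4-(PMB-oxy)-6,10-dimethyl-2-methylidenedodeca-6,10-dienoate (both C3 epimers) | C/C(=C/CC/C(C)=C/CO[Si](C)(C)C(C)(C)C)[C@@H](O[Si](C)(C)C(C)(C)C)[C@H](OCc1ccc(OC)cc1)C(O)C(=C)C(=O)OC | intermediate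
21 | methyl (4R,5R,6Z,10E)-5-(TBS-oxy)-3,12-dihydroxy-4-(PMB-oxy)-6,10-dimethyl-2-methylidenedodeca-6,10-dienoate (both C3 epimers) | C/C(=C/CC/C(C)=C/CO)[C@@H](O[Si](C)(C)C(C)(C)C)[C@H](OCc1ccc(OC)cc1)C(O)C(=C)C(=O)OC | intermediate
22 | methyl (4R,5R,6Z,10E)-5-(TBS-oxy)-3-hydroxy-4-(PMB-oxy)-6,10-dimethyl-2-methylidene-12-oxododeca-6,10-dienoate (both C3 epimers) | C/C(=C/CC/C(C)=C/C=O)[C@@H](O[Si](C)(C)C(C)(C)C)[C@H](OCc1ccc(OC)cc1)C(O)C(=C)C(=O)OC | intermediate
23 | methyl (2Z,4R,5R,6Z,10E)-2-(bromomethyl)-5-(TBS-oxy)-4-(PMB-oxy)-6,10-dimethyl-12-oxododeca-2,6,10-trienoate | C/C(=C/CC/C(C)=C/C=O)[C@@H](O[Si](C)(C)C(C)(C)C)[C@H](OCc1ccc(OC)cc1)/C=C(\CBr)C(=O)OC | intermediate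
24 | allylchromium dichloride from 23 (CrCl2 group in place of bromine) | C/C(=C/CC/C(C)=C/C=O)[C@@H](O[Si](C)(C)C(C)(C)C)[C@H](OCc1ccc(OC)cc1)/C=C(\C[Cr](Cl)Cl)C(=O)OC | intermediate
25 | methyl 2-[(1S,2R,3E,7Z,9R,10R)-9-(TBS-oxy)-2-hydroxy-10-(PMB-oxy)-4,8-dimethylcyclodeca-3,7-dien-1-yl]prop-2-enoate | C=C(C(=O)OC)[C@H]1[C@H](O)/C=C(\C)CC/C=C(/C)[C@@H](O[Si](C)(C)C(C)(C)C)[C@@H]1OCc2ccc(OC)cc2 | intermediate
26 | 8α-(PMB-oxy)-9β-(TBS-oxy)-germacra-1(10)Z,4E,11(13)-trien-12,6α-olide (6R,7S,8R,9R; H6β, H7α) | C=C1C(=O)O[C@@H]2/C=C(\C)CC/C=C(/C)[C@@H](O[Si](C)(C)C(C)(C)C)[C@H](OCc3ccc(OC)cc3)[C@@H]12 | intermediate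
27 | 8α-hydroxy-9β-(TBS-oxy)-germacra-1(10)Z,4E,11(13)-trien-12,6α-olide (configuration as in 26) | C=C1C(=O)O[C@@H]2/C=C(\C)CC/C=C(/C)[C@@H](O[Si](C)(C)C(C)(C)C)[C@H](O)[C@@H]12 | intermediate
28 | methyl angelate, methyl (2Z)-2-methylbut-2-enoate | C/C=C(/C)C(=O)OC | starting material
29 | (2Z)-2-methylbut-2-en-1-ol | C/C=C(/C)CO | intermediate
30 | [(2R,3S)-2,3-dimethyloxiran-2-yl]methanol | OC[C@@]1(C)O[C@H]1C | intermediate
31 | (2S,3S)-2,3-dimethyloxirane-2-carboxylic acid | OC(=O)[C@@]1(C)O[C@H]1C | intermediate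
32 | (2S,3S)-2,3-dimethyloxirane-2-carboxylic 2,4,6-trichlorobenzoic anhydride | O=C(OC(=O)[C@@]1(C)O[C@H]1C)c2c(Cl)cc(Cl)cc2Cl | intermediate
33 | 8α-[(2S,3S)-2,3-dimethyloxirane-2-carbonyloxy]-9β-(TBS-oxy)-germacra-1(10)Z,4E,11(13)-trien-12,6α-olide | C=C1C(=O)O[C@@H]2/C=C(\C)CC/C=C(/C)[C@@H](O[Si](C)(C)C(C)(C)C)[C@H](OC(=O)[C@@]3(C)O[C@H]3C)[C@@H]12 | intermediate
34 | 8α-[(2S,3S)-2,3-dimethyloxirane-2-carbonyloxy]-9β-hydroxy-germacra-1(10)Z,4E,11(13)-trien-12,6α-olide | C=C1C(=O)O[C@@H]2/C=C(\C)CC/C=C(/C)[C@@H](O)[C@H](OC(=O)[C@@]3(C)O[C@H]3C)[C@@H]12 | intermediate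
35 | CNP0304643.2, (3aS,4R,5R,6Z,10E,11aR)-5-acetoxy-6,10-dimethyl-3-methylidene-2-oxo-2,3,3a,4,5,8,9,11a-octahydrocyclodeca[b]furan-4-yl (2S,3S)-2,3-dimethyloxirane-2-carboxylate | C=C1C(=O)O[C@@H]2/C=C(\C)CC/C=C(/C)[C@@H](OC(C)=O)[C@H](OC(=O)[C@@]3(C)O[C@H]3C)[C@@H]12 | target

**Step count and risks**
Total: 27 steps. Longest linear sequence: 20 steps (steps 1–7, 12–21, 25–27).

The three steps most likely to fail:

Step 20 (macrocyclisation: yield, and above all the facial selectivity at C7 relative to C8). The fallback sets out from 22 and rejoins the route at 26. Alcohol 22 is converted with ClCO2Me/pyridine into the allylic carbonate methyl (4R,5R,6Z,10E)-5-(TBS-oxy)-3-[(methoxycarbonyl)oxy]-4-(PMB-oxy)-6,10-dimethyl-2-methylidene-12-oxododeca-6,10-dienoate F2. Under Pd(PPh3)4 (zerovalent palladium, catalytic) and Et2Zn in THF at high dilution, F2 is ionised to a π-allylpalladium and transmetalated to an allylzinc (umpolung). This closes onto the enal to give hydroxy ester 25, which lactonises (catalytic DBU if needed) to 26. The ring is then closed by a different organometallic with a different transition state, so the sense of induction from C8 is decided anew.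

Step 12 (diastereoselectivity at C9). The fallback sets out from 16, taken as the C9 epimer mixture from step 12, and returns to 16 as a single epimer. Dess–Martin oxidation gives the enone (2R,4Z,8E)-10-(TBS-oxy)-2-(PMB-oxy)-4,8-dimethyl-1-(TES-oxy)deca-4,8-dien-3-one F1. Corey–Bakshi–Shibata reduction ((R)-2-methyl-CBS-oxazaborolidine, catecholborane, toluene, −78 °C, alkenyl group as the large substituent) then sets C9 by catalyst control instead of substrate control. The choice of the (R)-catalyst rests on that assumption about the large group and would be confirmed on the first run.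

Step 26 (HF on a compound carrying the epoxy ester and the acid-sensitive 1,5-diene). The fallback sets out from 26 and rejoins at 35, changing the order of the endgame so that the epoxide never meets HF. HF·pyridine on 26 gives 9β-hydroxy-8α-(PMB-oxy)-germacra-1(10)Z,4E,11(13)-trien-12,6α-olide F3. Ac2O/pyridine/DMAP gives 9β-acetoxy-8α-(PMB-oxy)-germacra-1(10)Z,4E,11(13)-trien-12,6α-olide F4. DDQ gives 9β-acetoxy-8α-hydroxy-germacra-1(10)Z,4E,11(13)-trien-12,6α-olide F5. Yamaguchi esterification of F5 with 31 (through 32) delivers 35 directly. The price is a possible acetyl shift from O9 to O8 during the last step.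

**Further compounds**
F1 | step 12 | (2R,4Z,8E)-10-(TBS-oxy)-2-(PMB-oxy)-4,8-dimethyl-1-(TES-oxy)deca-4,8-dien-3-one | C/C(=C/CC/C(C)=C/CO[Si](C)(C)C(C)(C)C)C(=O)[C@H](OCc1ccc(OC)cc1)CO[Si](CC)(CC)CC
F2 | step 20 | methyl (4R,5R,6Z,10E)-5-(TBS-oxy)-3-[(methoxycarbonyl)oxy]-4-(PMB-oxy)-6,10-dimethyl-2-methylidene-12-oxododeca-6,10-dienoate | C/C(=C/CC/C(C)=C/C=O)[C@@H](O[Si](C)(C)C(C)(C)C)[C@H](OCc1ccc(OC)cc1)C(OC(=O)OC)C(=C)C(=O)OC
F3 | step 26 | 9β-hydroxy-8α-(PMB-oxy)-germacra-1(10)Z,4E,11(13)-trien-12,6α-olide | C=C1C(=O)O[C@@H]2/C=C(\C)CC/C=C(/C)[C@@H](O)[C@H](OCc3ccc(OC)cc3)[C@@H]12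
F4 | step 26 | 9β-acetoxy-8α-(PMB-oxy)-germacra-1(10)Z,4E,11(13)-trien-12,6α-olide | C=C1C(=O)O[C@@H]2/C=C(\C)CC/C=C(/C)[C@@H](OC(C)=O)[C@H](OCc3ccc(OC)cc3)[C@@H]12
F5 | step 26 | 9β-acetoxy-8α-hydroxy-germacra-1(10)Z,4E,11(13)-trien-12,6α-olide | C=C1C(=O)O[C@@H]2/C=C(\C)CC/C=C(/C)[C@@H](OC(C)=O)[C@H](O)[C@@H]12
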